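**Odd pair.** Larch was charged twice the G of cedar, over the same time and with the same X, yet at 40.0 h larch still holds 59.9% of its charge as G against 52.8% in cedar. With the same catalyst I expected far more left in larch.

| flask | G | X | remark | time |
|---|---|---|---|---|
| cedar | 0.17 M (fed, over 40 h) | 38 mM | run made earlier |  |
| larch | 0.38 M (fed, over 40 h) | 38 mM | run made earlier |  |
| flask | 0.25 M (fed, over 40 h) | 38 mM |  | 40 h |

| run | time / h | Q / % | L / % | G / % | J / % |
|---|---|---|---|---|---|
| cedar | 8.00 | 1.0 | 1.7 | 17.2 | 1.2 |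
| cedar | 15.0 | 0 | 2.1 | 28.1 | 6.4 |
| cedar | 25.0 | 0.2 | 3.2 | 40.3 | 17.0 |
| cedar | 30.0 | 0.3 | 5.4 | 45.0 | 24.9 |
| cedar | 40.0 | 0.4 | 5.4 | 52.8 | 41.9 |
| larch | 4.00 | 0.2 | 0.2 | 9.5 | 0.4 |
| larch | 10.0 | 0 | 1.5 | 21.2 | 3.9 |
| larch | 20.0 | 0.4 | 2.5 | 36.1 | 10.7 |
| larch | 30.0 | 0.9 | 4.8 | 48.2 | 22.9 |
| larch | 40.0 | 0.4 | 4.5 | 59.9 | 35.7 |

(readings scatter by 0.5 percentage points)

- percent here means G units held: one Z or E counts as two
- reactions considered so far: G + X -> L; L -> Q; Q -> X + J; G + Q <-> Z; J + Q -> E
- percentages count the whole charge, also what has not yet gone in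

* the species in which most of what was charged as G, at 40 h sits (Q / J / L / G)
* the largest share itself, whichever of these holds it, in percent of the G charged

**Clearing it.** The catalyst keeps no fixed pace: at that time [L] stands at 17.1 mM in larch and 9.18 mM in cedar. From 30.0 h to 40.0 h, cedar gains J at 0.315 h⁻¹ times [L]. The last cedar reading gives the half-load level [G][X]/[L], with [X] the charge less L and Q: the [G] at which L and X stand equal, the usual Michaelis constant, 275 mM. Larch's [G], 228 mM, lies below it, so uptake there still climbs with [G].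

**My rounds.** I put the ceiling in the flask at 12.0 mM h⁻¹. I scale it by m[G]/(m[G]+level), with m = 0.603, larch's midpoint G over its end G, standing for the mean over the run. Starting from 125 mM at the end, the rounds give 147 mM, 133 mM and 142 mM. They swing, so I take the mean of the last two, 138 mM, or 55.0% of the charge, which leaves G the largest.

**The forecast.** It gives G at 55.5%: “G holds the most”.

**The flask.** G holds 55.8%.

    G + X → L (k = 0.0191 M⁻¹ min⁻¹)
    L → Q (k = 0.00586 min⁻¹)
    Q → X + J (k = 0.610 min⁻¹)
    G + Q ⇌ Z, settled at all times (K = 5.80 M⁻¹)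
    J + Q → E (k = 0.00262 M⁻¹ min⁻¹)

Up to 40 h the flask's step from G + X to L turned over 44.1% of the charge, a mean of 2.76 mM h⁻¹, less than the feed of 6.25 mM h⁻¹, while the steps to Z (0.0359%) and E (0.00833%) took hardly any of that. At the flask's final [G], the half-load level puts 33.7% of the catalyst in L, and the flask shows 30.4%.

**Second flask.** For a neighbour flask, like this one but charged with 0.62 M of G, the same rounds from my flask share give 415 mM and 392 mM, a mean of 65.1% of the charge. That flask ends with 65.5% as G.

The data come from a simulation on assumed constants.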